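The plan cuts the central dioxepinone ring at two bonds of its lactone: carbonyl carbon to ring A (the methoxy/methyl ring) and ester oxygen to ring B (the phthalide ring). The excised unit is CO2. The key step exploits the fact that this O–C(=O) unit bridges a ring A carbon ortho to the ether oxygen and a ring B carbon para to the phthalide carbonyl: an arylmagnesium made on ring A captures CO2, and the carboxylate then displaces a ring B fluoride, closing the seven-membered ring in one operation. The precursor is an iodo/fluoro diaryl ether assembled by SNAr; the labile lactol centre is set last through a chiral benzylic acetal.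

Key step: step 9

Remark: the lactol carbon of a 3-hydroxyphthalide can epimerize through its ring-opened formyl acid, so this centre is carried racemic, set in step 11 and unveiled in step 12 under neutral, aprotic conditions.

Step 1
Reactants: 1 2-hydroxy-3-methoxy-5-methylbenzaldehyde
Product: 2 2-(benzyloxy)-3-methoxy-5-methylbenzaldehyde
Conditions: BnBr, K2CO3, DMF, rt
Reagents that add atoms: benzyl bromide, BrCc1ccccc1
Why: Williamson ether synthesis on the salicylaldehyde phenoxide should proceed cleanly and installs a benzyl group on the ring A oxygen that must remain distinct from the methoxy group until step 10.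

Step 2
Reactants: 2 2-(benzyloxy)-3-methoxy-5-methylbenzaldehyde
Product: 3 2-(benzyloxy)-6-iodo-3-methoxy-5-methylbenzaldehyde
Conditions: NIS, TFA, MeCN, rt to 50 °C
Reagents that add atoms: N-iodosuccinimide, O=C1CCC(=O)N1I
Why: Electrophilic aromatic iodination (SEAr): only two ring positions are open and the in-plane 3-methoxy group should steer the iodonium to its para position (C6, between the methyl and formyl groups) and not to its more congested ortho position, as is usual for halogenation of 2,3-dialkoxybenzaldehydes.

Step 3
Reactants: 3 2-(benzyloxy)-6-iodo-3-methoxy-5-methylbenzaldehyde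
Product: 5 2-(benzyloxy)-6-iodo-3-methoxy-5-methylphenol, via aryl formate 4 (not isolated)
Conditions: mCPBA, CH2Cl2, 0 °C to rt; then K2CO3 (cat.), MeOH, rt
Reagents that add atoms: mCPBA, OOC(=O)c1cccc(Cl)c1
Why: Baeyer–Villiger (Dakin-type) oxidation: the electron-rich aryl group with its ortho alkoxy substituent migrates in preference to hydride to give formate 4, which mild methanolysis should convert into the phenol without touching the aryl iodide or the benzyl ether.

Step 4
Reactants: 6 3,4-difluoroanisole
Product: 8 1,2-difluoro-4-methoxy-3-methylbenzene, via aryllithium 7 (not isolated)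
Conditions: n-BuLi, THF, −78 °C; then MeI, −78 °C to rt
Reagents that add atoms: iodomethane, CI
Why: Directed ortho-metalation: the hydrogen flanked by OMe and F is the most acidic and best coordinated site of 6, and aryllithium 7, kept at −78 °C to avoid loss of LiF, should be methylated by MeI.

Step 5
Reactants: 8 1,2-difluoro-4-methoxy-3-methylbenzene
Product: 10 2,3-difluoro-5-methoxy-4-methylbenzaldehyde, via aryllithium 9 (not isolated)
Conditions: LiTMP (from n-BuLi and 2,2,6,6-tetramethylpiperidine), THF, −78 °C; then DMF, −78 to 0 °C; aq. HCl
Reagents that add atoms: N,N-dimethylformamide, CN(C)C=O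
Why: Acidity-controlled directed ortho-metalation: with a hindered lithium amide the hydrogen next to fluorine (ortho to one C–F and meta to the other) should be removed in preference to the one next to OMe, and aryllithium 9 is formylated by DMF.

Step 6
Reactants: 10 2,3-difluoro-5-methoxy-4-methylbenzaldehyde
Product: 13 4,5-difluoro-3-hydroxy-7-methoxy-6-methylisobenzofuran-1(3H)-one (racemic), via lithium amino alkoxide 11 (not isolated), via ortho-lithiated amino alkoxide 12 (not isolated)
Conditions: LiN(Me)CH2CH2NMe2 (from n-BuLi and N,N,N'-trimethylethylenediamine), THF, −20 °C; n-BuLi, −20 °C; CO2, −78 °C to rt; aq. HCl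
Reagents that add atoms: carbon dioxide, O=C=O
Why: Directed ortho-metalation with in situ protection of the aldehyde: addition of the lithium amide gives α-amino alkoxide 11, which directs lithiation to the single remaining ring hydrogen (also ortho to OMe), 12 is carboxylated by CO2, and acidic work-up should release the 2-formylbenzoic acid, which closes to the racemic lactol by ring-chain tautomerism.

Step 7
Reactants: 5 2-(benzyloxy)-6-iodo-3-methoxy-5-methylphenol; 13 4,5-difluoro-3-hydroxy-7-methoxy-6-methylisobenzofuran-1(3H)-one
Product: 16 4-[2-(benzyloxy)-6-iodo-3-methoxy-5-methylphenoxy]-5-fluoro-3-hydroxy-7-methoxy-6-methylisobenzofuran-1(3H)-one (racemic), via potassium formylbenzoate 14 (not isolated), via potassium aryloxy formylbenzoate 15 (not isolated)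
Conditions: K2CO3, DMSO, 100 °C; then aq. HCl
Reagents that add atoms: none
Why: Nucleophilic aromatic substitution (SNAr): under carbonate the lactol opens to formyl benzoate 14, in which only the fluorine ortho to the formyl group is activated (the other is para to the non-activating carboxylate), so the phenoxide of 5 should displace it selectively, and acidification recloses the lactol.

Step 8
Reactants: 16 4-[2-(benzyloxy)-6-iodo-3-methoxy-5-methylphenoxy]-5-fluoro-3-hydroxy-7-methoxy-6-methylisobenzofuran-1(3H)-one
Product: 17 4-[2-(benzyloxy)-6-iodo-3-methoxy-5-methylphenoxy]-5-fluoro-3,7-dimethoxy-6-methylisobenzofuran-1(3H)-one (racemic)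
Conditions: MeOH, H2SO4 (cat.), reflux
Reagents that add atoms: methanol, CO
Why: Acid-catalysed pseudo-ester formation (Fischer-type acetalization of a 3-hydroxyphthalide) should mask the acidic lactol and its latent aldehyde before the organomagnesium step and holds the lactone carbonyl coplanar with ring B, para to the remaining fluorine.

Step 9
Reactants: 17 4-[2-(benzyloxy)-6-iodo-3-methoxy-5-methylphenoxy]-5-fluoro-3,7-dimethoxy-6-methylisobenzofuran-1(3H)-one
Product: 20 protected depsidone (ring A OBn; ring B OMe; methyl acetal at the phthalide carbon; racemic), via arylmagnesium chloride 18 (not isolated), via chloromagnesium carboxylate 19 (not isolated)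
Conditions: iPrMgCl·LiCl, THF, −40 °C; CO2 (1 atm), −40 °C to rt; then THF removed, Cs2CO3, anhydrous DMSO, 100 °C
Reagents that add atoms: carbon dioxide, O=C=O
Why: Iodine–magnesium exchange at the ring A carbon between the methyl group and the diaryl ether oxygen gives arylmagnesium 18, which adds to CO2 and so forms the aryl–carbonyl C–C bond of carboxylate 19; after the switch to Cs2CO3/DMSO the carboxylate oxygen adds to the fluorine-bearing ring B carbon and fluoride leaves (addition–elimination through a Meisenheimer intermediate), which forms the ester O–aryl bond and the central ring. The closest known reaction types are halogen–magnesium exchange with carboxylation and SNAr lactonization of a benzoate onto a tethered activated fluoroarene, here run as one telescoped operation. The seven-membered dioxepinone closes in a 7-exo-trig addition of oxygen to the C–F carbon. No stereocenter is formed; the racemic methyl acetal only masks the lactol. The step needs chemoselective exchange (aryl iodide before lactone carbonyl or C–F), secured by the fast I/Mg exchange at −40 °C and immediate CO2 quench, and site-selective O-arylation, secured because the C–F carbon is the only leaving-group-bearing ring B position para to the coplanar phthalide carbonyl, while ipso attack at the ether carbon (Smiles path) is meta to it and unactivated.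

Step 10
Reactants: 20 protected depsidone
Product: 21 racemic lactol (constitution of the target; both configurations at the lactol carbon)
Conditions: BCl3, pentamethylbenzene, CH2Cl2, −78 to 0 °C; then H2O/THF
Reagents that add atoms: water, O
Why: Lewis acid ether cleavage with BCl3: chelation to the phthalide carbonyl should direct demethylation of the adjacent ring B methoxy group, the benzyl ether is cleaved with pentamethylbenzene as cation scavenger, the acetal methoxy group is ionized and replaced by OH on aqueous work-up, and the unchelated ring A methoxy group should survive at low temperature.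

Step 11
Reactants: 21 racemic lactol
Product: 23 (R)-acetal of the lactol with 1-phenylethanol, via (3S)-acetal epimer 22 (not isolated)
Conditions: 1-phenylethanol (the enantiomer that gives the (R)-acetal, chosen by trial), CSA (cat.), 4 Å MS, toluene, 40 °C, slow crystallization
Reagents that add atoms: 1-phenylethanol, CC(O)c1ccccc1
Why: Acid-catalysed acetal (pseudo-ester) formation under thermodynamic control: the acetal carbon epimerizes through the ring-opened hemiacetal or oxocarbenium ion while the carbinol centre of the auxiliary is fixed, so the epimers 22 and 23 interconvert and crystallization-induced diastereomer transformation should drain the mixture into one crystalline epimer, which for the chosen enantiomer of the alcohol is 23 with the (R) acetal carbon, whose configuration is thus controlled by the 1-phenylethyl group.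

Step 12
Reactants: 23 (R)-acetal of the lactol with 1-phenylethanol
Product: 24 CNP0211607.1 (target; (R) lactol carbon)
Conditions: H2 (1 atm), 10% Pd/C, EtOAc, 0 °C to rt; filtration and evaporation below 25 °C
Reagents that add atoms: none
Why: Hydrogenolysis of the benzylic C–O bond of the 1-phenylethyl group leaves all four bonds of the acetal carbon untouched, so the (R) configuration set in step 11 should be carried into the lactol with retention, and the neutral aprotic medium suppresses ring-chain epimerization.

Compound list

1 | 2-hydroxy-3-methoxy-5-methylbenzaldehyde | COc1cc(C)cc(C=O)c1O | starting material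
2 | 2-(benzyloxy)-3-methoxy-5-methylbenzaldehyde | COc1cc(C)cc(C=O)c1OCc1ccccc1 | intermediate
3 | 2-(benzyloxy)-6-iodo-3-methoxy-5-methylbenzaldehyde | COc1cc(C)c(I)c(C=O)c1OCc1ccccc1 | intermediate
4 | 2-(benzyloxy)-6-iodo-3-methoxy-5-methylphenyl formate | COc1cc(C)c(I)c(OC=O)c1OCc1ccccc1 | intermediate
5 | 2-(benzyloxy)-6-iodo-3-methoxy-5-methylphenol | COc1cc(C)c(I)c(O)c1OCc1ccccc1 | intermediate
6 | 3,4-difluoroanisole (1,2-difluoro-4-methoxybenzene) | COc1ccc(F)c(F)c1 | starting material
7 | (2,3-difluoro-6-methoxyphenyl)lithium | COc1ccc(F)c(F)c1[Li] | intermediate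
8 | 1,2-difluoro-4-methoxy-3-methylbenzene | COc1ccc(F)c(F)c1C | intermediate
9 | (2,3-difluoro-5-methoxy-4-methylphenyl)lithium | COc1cc([Li])c(F)c(F)c1C | intermediate
10 | 2,3-difluoro-5-methoxy-4-methylbenzaldehyde | COc1cc(C=O)c(F)c(F)c1C | intermediate
11 | lithium (2,3-difluoro-5-methoxy-4-methylphenyl){[2-(dimethylamino)ethyl](methyl)amino}methanolate | COc1cc(C(O[Li])N(C)CCN(C)C)c(F)c(F)c1C | intermediate
12 | ring-lithiated derivative of 11 (lithium on the ring carbon between the methoxy-bearing and the amino alkoxide-bearing carbons) | COc1c([Li])c(C(O[Li])N(C)CCN(C)C)c(F)c(F)c1C | intermediate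
13 | 4,5-difluoro-3-hydroxy-7-methoxy-6-methylisobenzofuran-1(3H)-one (racemic) | COc1c(C)c(F)c(F)c2c1C(=O)OC2O | intermediate
14 | potassium 3,4-difluoro-2-formyl-6-methoxy-5-methylbenzoate | COc1c(C)c(F)c(F)c(C=O)c1C(=O)[O-].[K+] | intermediate
15 | potassium 3-[2-(benzyloxy)-6-iodo-3-methoxy-5-methylphenoxy]-4-fluoro-2-formyl-6-methoxy-5-methylbenzoate | COc1cc(C)c(I)c(Oc2c(F)c(C)c(OC)c(C(=O)[O-])c2C=O)c1OCc1ccccc1.[K+] | intermediate
16 | 4-[2-(benzyloxy)-6-iodo-3-methoxy-5-methylphenoxy]-5-fluoro-3-hydroxy-7-methoxy-6-methylisobenzofuran-1(3H)-one (racemic) | COc1cc(C)c(I)c(Oc2c(F)c(C)c(OC)c3c2C(O)OC3=O)c1OCc1ccccc1 | intermediate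
17 | 4-[2-(benzyloxy)-6-iodo-3-methoxy-5-methylphenoxy]-5-fluoro-3,7-dimethoxy-6-methylisobenzofuran-1(3H)-one (racemic) | COc1cc(C)c(I)c(Oc2c(F)c(C)c(OC)c3c2C(OC)OC3=O)c1OCc1ccccc1 | intermediate
18 | arylmagnesium chloride from 17 (MgCl in place of iodine) | COc1cc(C)c([Mg]Cl)c(Oc2c(F)c(C)c(OC)c3c2C(OC)OC3=O)c1OCc1ccccc1 | intermediate
19 | chloromagnesium carboxylate from 18 (CO2MgCl in place of MgCl) | COc1cc(C)c(C(=O)O[Mg]Cl)c(Oc2c(F)c(C)c(OC)c3c2C(OC)OC3=O)c1OCc1ccccc1 | intermediate
20 | protected depsidone: target skeleton with benzyl ether on the ring A phenol, methyl ether on the ring B phenol and methyl acetal at the phthalide carbon (racemic) | COc1cc(C)c2c(c1OCc1ccccc1)Oc1c(c(C)c(OC)c3c1C(OC)OC3=O)OC2=O | intermediate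
21 | racemic lactol with the constitution of the target | COc1cc(C)c2c(c1O)Oc1c(c(C)c(O)c3c1C(O)OC3=O)OC2=O | intermediate
22 | 1-phenylethyl acetal of 21 with (S) acetal carbon (configuration of the auxiliary not encoded in the SMILES of 22, 23 or the free alcohol) | COc1cc(C)c2c(c1O)Oc1c(c(C)c(O)c3c1[C@@H](OC(C)c1ccccc1)OC3=O)OC2=O | intermediate
23 | 1-phenylethyl acetal of 21 with (R) acetal carbon | COc1cc(C)c2c(c1O)Oc1c(c(C)c(O)c3c1[C@H](OC(C)c1ccccc1)OC3=O)OC2=O | intermediate
24 | CNP0211607.1, depsidone with (R)-configured hydroxyphthalide carbon | COc1cc(C)c2c(c1O)Oc1c(c(C)c(O)c3c1[C@H](O)OC3=O)OC2=O | target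

Total step count: 12. Longest linear sequence: 9 steps (steps 1–3 then 7–12; the branch through steps 4–6 then 7–12 is equally long).

Steps most likely to fail

Step 9. A carboxylate is a weak nucleophile for a fluoride activated by a single para acyl group, so the ring closure may stall at the acid stage. The arylmagnesium may also add to the lactone carbonyl or displace the fluoride itself before CO2 arrives, and the product lactone may be opened if the medium is not dry. Fallback: setting out from 17, the activated fluoride is first displaced by a hydroxide surrogate (benzaldoxime, Cs2CO3, DMSO, 80 °C; SNAr by the oximate, then loss of benzonitrile) to give the ortho-hydroxy diaryl ether F1. Intramolecular alkoxycarbonylation of its aryl iodide (Pd(OAc)2, Xantphos, CO 1 atm, Et3N, toluene, 90 °C) then closes the lactone and comes back to the route at 20.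

Step 7. Substitution by the doubly ortho-substituted phenoxide may be slow on a ring that carries a carboxylate and a para methoxy group, and the aldehyde may degrade at the temperature then required. Fallback: setting out from 13, alkylation of the open carboxylate (MeI, K2CO3, DMF) gives the neutral and more electrophilic methyl ester aldehyde F2. SNAr with 5 (Cs2CO3, DMF, 60 °C) at the fluorine ortho to the formyl group gives the diaryl ether methyl ester F3; its ester, twisted by two ortho neighbours, should activate the other fluorine only weakly. Saponification (LiOH, THF/H2O, then aq. HCl) comes back to the route at 16.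

Step 11. The two acetal epimers may show little thermodynamic bias, or the benzylic alcohol may be lost under acid by elimination or etherification. Fallback: setting out from 21, benzyl alcohol with catalytic CSA gives the racemic benzyl acetal F4. Preparative chromatography on a chiral phase gives the (R)-benzyl acetal F5, while the (S)-benzyl acetal F6 is re-racemized with CSA/benzyl alcohol and recycled. Hydrogenolysis of F5 (H2, Pd/C, EtOAc) comes back to the route at 24.

Further compounds

F1 | step 9 | 4-[2-(benzyloxy)-6-iodo-3-methoxy-5-methylphenoxy]-5-hydroxy-3,7-dimethoxy-6-methylisobenzofuran-1(3H)-one (racemic) | COc1cc(C)c(I)c(Oc2c(O)c(C)c(OC)c3c2C(OC)OC3=O)c1OCc1ccccc1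
F2 | step 7 | methyl 3,4-difluoro-2-formyl-6-methoxy-5-methylbenzoate | COc1c(C)c(F)c(F)c(C=O)c1C(=O)OC
F3 | step 7 | methyl 3-[2-(benzyloxy)-6-iodo-3-methoxy-5-methylphenoxy]-4-fluoro-2-formyl-6-methoxy-5-methylbenzoate | COc1cc(C)c(I)c(Oc2c(F)c(C)c(OC)c(C(=O)OC)c2C=O)c1OCc1ccccc1
F4 | step 11 | benzyl acetal of 21 (racemic) | COc1cc(C)c2c(c1O)Oc1c(c(C)c(O)c3c1C(OCc1ccccc1)OC3=O)OC2=O
F5 | step 11 | benzyl acetal of 21 with (R) acetal carbon | COc1cc(C)c2c(c1O)Oc1c(c(C)c(O)c3c1[C@H](OCc1ccccc1)OC3=O)OC2=O
F6 | step 11 | benzyl acetal of 21 with (S) acetal carbon | COc1cc(C)c2c(c1O)Oc1c(c(C)c(O)c3c1[C@@H](OCc1ccccc1)OC3=O)OC2=O
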